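## The problem

CNP0280971.1 is a (+)-epicatechin unit, (2S,3S) with the C2 aryl group and the C3 hydroxyl cis on ring C. Its C8 carries a methine carbon that also bears a 3,4-dihydroxyphenyl ring and C2 of a 4,6-dihydroxy-2,3-dihydrobenzofuran. Two of the four stereocentres are those of a purchasable flavan-3-ol. The other two, the methine (R) and dihydrobenzofuran C2 (S), are a vicinal pair lying five and six bonds from the flavan centres, so the flavan cannot be relied on to direct them, but they can control each other if both are made in one ring-forming event. The methine is flanked by two very electron-rich arenes and a secondary ether carbon, which makes every bond to it crowded. The molecule has eight phenols and one secondary alcohol, and the free polyphenol is oxidised in air and base. The O1–C2 bond of ring C is a benzylic ether that ionises under acid with loss of the C2 configuration, and the doubly benzylic methine can shed an aryl group under acid, so the late steps must be neutral or mildly basic and the last one hydrogenolytic. On ring A, O7 has to be told apart from O5. The enabling feature is that the methine lies ortho to the C7 hydroxyl: O7, C7, C8 and the methine form an o-quinone methide (a 1-oxadiene). Adding a two-carbon glycolate enolate across it delivers dihydrobenzofuran C2 with its oxygen and C3 as a lactone carbonyl, sets both new centres in a six-membered ring and ties up O7 for the time being.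

## Retrosynthesis

Target 27 is traced to its nona-O-benzyl ether 26. One protecting group for all nine hydroxyls allows a single neutral hydrogenolysis at the end, and benzyl ethers survive organolithium, Grignard, hydride, fluoride and copper chemistry.

In 26 the aryl–oxygen bond O1–C7a of the dihydrobenzofuran is cut, giving bromo alcohol 25. The neighbouring cut, O1–C2, would need an SN2 displacement with inversion at a hindered secondary carbon next to the diarylmethine, where aryl participation threatens. The aryl–oxygen cut leaves the C2–O bond untouched, so C2 keeps its configuration. The forward reaction is a 5-exo copper-catalysed O-arylation of a secondary alcohol.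

In 25 the C3–C3a bond is cut, giving terminal epoxide 21 and ortho-bromoaryl Grignard reagent 24. Reagent 24 comes from iodide 23 by iodine–magnesium exchange, and 23 from bromide 22 by iodination. The obvious neighbour, opening a lactone with 24 to an aryl ketone, was set aside for three reasons:
- it leaves an enolisable α-silyloxy ketone next to the new stereocentre;
- a hindered, basic Grignard reagent can enolise the aryl ester;
- it ends with an acid-mediated deoxygenation on a substrate carrying an acid-labile benzylic ether and methine.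

Attack at the CH2 end of an epoxide touches no stereocentre and frees the C2 hydroxyl in the same step.

Epoxide 21 is traced through hydroxy tosylate alkoxide 20, tosylate 19, alcohol 18 and phenol diol 17 to lactone 16. The epoxide oxygen is the silyloxy oxygen of 16 and the epoxide CH2 is its carbonyl carbon, so the lactone is used up rather than excised. The forward steps are hydride reduction, O7 benzylation, sulfonylation and fluoride-triggered ring closure, all with retention.

Lactone 16 is cut at the methine–C3 bond and the O7–acyl bond, giving carbinol 10 (through o-quinone methide 15) and acyl imidazole 14.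
- Cutting methine–C8 instead (a benzylic cation attacking the flavan) would raise C6/C8 regiochemistry and leave both centres to acyclic control.
- Cutting the methine–catechol bond would set one centre at a time.
- The chosen cut makes both centres in one catalytic step inside a ring where cis and trans are defined, and uses O7 as a built-in nucleophile.

Carbinol 10 is a flavan with one extra aryl carbinol, and 14 is a two-carbon acyl donor. The forward reaction must be catalyst-controlled, cis-selective and free of epimerisation.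

Acyl imidazole 14 is traced to silyloxy acid 13 and then, through bis-silyl compound 12, to glycolic acid 11. The silyl ether is chosen because fluoride removes it in the presence of benzyl ethers and thereby triggers epoxide formation.

Carbinol 10 is cut at the methine–aryl bond into hydroxy aldehyde 7 and Grignard reagent 9, which is made from bromide 8. The reverse polarity (aryllithium 5 adding to an aryl aldehyde) would give a carbinol with O7 still benzylated and would need oxidation, debenzylation and reduction afterwards. Placing the carbonyl on the flavan lets the O7 release come first and the Grignard addition deliver the free o-hydroxy carbinol directly.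

Aldehyde 7 comes from 6 by cleavage of the one benzyl ether ortho to the formyl group, which is what distinguishes O7 from O5. Aldehyde 6 comes from bromide 4 through aryllithium 5; 4 comes from 3 by benzylation of O3; 3 comes from 2 by C8-selective bromination; and 2 comes from (+)-epicatechin 1 by benzylation of the phenols. Compound 1 supplies both ring C stereocentres.

## Roads not taken

Alternative 1: The C2–C3 bond of the dihydrobenzofuran is cut. In the forward direction aryldiazoacetate A1, whose ortho oxygen carries the 2,2-diarylethyl group, loses nitrogen on a chiral dirhodium tetracarboxylate. The carbene inserts into the ether C–H bond (1,5 insertion) and gives the cis dihydrobenzofuran-3-carboxylate A2.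
- Merits: the ring closure is itself a catalytic asymmetric C–C bond formation. It needs no aryl halide and no copper step, and the reaction class is well studied for ethers.
- Weak points: the methine centre must already be in A1 as a single enantiomer, so the harder half of the vicinal pair is a separate problem. The ester at C3 has no place in the target and costs a saponification and a radical decarboxylation. The carbene carbon sits between two ortho silyloxy groups. The insertion site is a non-benzylic methylene next to a doubly benzylic methine C–H that could react instead, and the many benzyloxyarenes invite cyclopropanation.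
- Comparison: Alternative 1 is better in that C2 is set by a direct C–C ring closure. The chosen plan answers with one step (10 + 14 → 16) that creates both centres of the pair, and the extra carbonyl of 16 is converted into C3 rather than removed.

Alternative 2: Ring A is cut at C8–C8a and C6–C7. Cyclobutenone A3 and siloxyalkyne A4 are heated together. Electrocyclic opening to a vinylketene, (2+2) addition to the alkyne, a second opening and a 6π closure give phenol A5. Ring C is then closed by displacement at C2 with inversion.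
- Merits: it is the most convergent plan, and the substitution pattern of ring A is unambiguous. O5, O7 and the C8a oxygen emerge already differentiated, which the chosen plan achieves only by chelation-controlled debenzylation in step 5. It does not depend on the rare enantiomeric series of the flavan.
- Weak points: the annulation sets no stereocentre. All four must be built into A3 and A4, and A4 already contains the vicinal methine/C2 pair that is the core problem, at a propargylic, epimerisable position. Prolonged heating and a later displacement at benzylic C2 both endanger configuration, and the fragment syntheses make this the longest route.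
- Comparison: Alternative 2 is better in phenol differentiation and in independence from 1. The chosen plan answers with two centres taken from 1 and two made in one catalytic step, at far lower step count.

Alternative 3: Ring C is cut at O1–C2 and C3–C4. The o-quinone methide generated from 2-hydroxybenzyl alcohol A6 adds across (Z)-enol acetate A7 in a hetero-Diels–Alder reaction and gives A8, with the C2 aryl and C3 acetoxy groups cis because the addition is suprafacial on a Z alkene.
- Merits: A8 is two steps from the target, the dienophile is small and achiral, and 1 is not needed. It uses the same quinone methide logic as the chosen plan.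
- Weak points: the methide terminus is an unsubstituted CH2 and the existing centres sit on the C8 side chain, so nothing in the substrate decides between the (2S,3S) and (2R,3R) ring C. A chiral acid catalyst would have to do so with an enol acetate. The regiochemistry rests on the aryl-bearing carbon, not the acetoxy-bearing one, becoming the cationic end. A6 again contains the unsolved vicinal pair.
- Comparison: Alternative 3 ends closer to the target and is better there. The chosen plan answers that its key step makes the difficult pair and takes the easy pair from 1, whereas Alternative 3 makes the easy pair with doubtful facial control and leaves the difficult one unaddressed.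

Key step: step 9

Assumption: (+)-epicatechin 1, the (2S,3S) antipode of the common natural flavan-3-ol, is bought as such and its two centres are carried through unchanged.

Assumption: the (5aS,10bR) triazolium precatalyst is taken to pair the Re face of the enolate with the Re face of the methide; if the sense of induction is the opposite, its antipode is used with no other change.

Shorthand used in names:
- "PBE-8-yl" = (2S,3S)-3,5,7-tris(benzyloxy)-2-[3,4-bis(benzyloxy)phenyl]chroman-8-yl.
- "7-HO-TBE-8-yl" = (2S,3S)-3,5-bis(benzyloxy)-2-[3,4-bis(benzyloxy)phenyl]-7-hydroxychroman-8-yl.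

## Route

Step 1
Reactants: 1 (+)-epicatechin
Product: 2 5,7,3',4'-tetra-O-benzyl-(+)-epicatechin (3-OH free)
Conditions: BnBr (4.4 equiv), K2CO3, DMF, 0 °C → rt, argon
Reagents that add atoms: benzyl bromide, BrCc1ccccc1
Why: Williamson etherification of the four phenols; carbonate does not deprotonate the secondary alcohol, and exclusion of air with a mild base keeps the 2,3-cis flavan from oxidising or epimerising at C2; no stereocentre is formed.

Step 2
Reactants: 2 5,7,3',4'-tetra-O-benzyl-(+)-epicatechin
Product: 3 8-bromo-5,7,3',4'-tetra-O-benzyl-(+)-epicatechin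
Conditions: NBS (1.0 equiv), CH2Cl2, −78 °C → rt
Reagents that add atoms: N-bromosuccinimide, O=C1CCC(=O)N1Br
Why: Electrophilic aromatic bromination; in 5,7-di-O-benzyl flavan-3-ols C8 is attacked in preference to C6, a selectivity established for benzylated catechins and epicatechins, and one equivalent at low temperature avoids dibromination.

Step 3
Reactants: 3 8-bromo-5,7,3',4'-tetra-O-benzyl-(+)-epicatechin
Product: 4 8-bromo-3,5,7,3',4'-penta-O-benzyl-(+)-epicatechin
Conditions: NaH, BnBr, Bu4NI (cat.), THF/DMF, 0 °C → rt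
Reagents that add atoms: benzyl bromide, BrCc1ccccc1
Why: Williamson etherification of the C3 alkoxide; the benzyl group keeps O3 from being acylated in the carbene step and leaves with the others at the end; C3 is not touched.

Step 4
Reactants: 4 8-bromo-3,5,7,3',4'-penta-O-benzyl-(+)-epicatechin
Product: 6 8-formyl-3,5,7,3',4'-penta-O-benzyl-(+)-epicatechin, via 8-lithio flavan 5 (not isolated)
Conditions: n-BuLi, THF, −78 °C; then DMF, −78 → 0 °C; H2O
Reagents that add atoms: N,N-dimethylformamide, CN(C)C=O
Why: Bromine–lithium exchange at −78 °C is faster than benzylic deprotonation, and the aryllithium is formylated by DMF (Bouveault formylation); quenching cold prevents transfer of the anion to an O-benzyl methylene.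

Step 5
Reactants: 6 8-formyl-3,5,7,3',4'-penta-O-benzyl-(+)-epicatechin
Product: 7 8-formyl-3,5,3',4'-tetra-O-benzyl-(+)-epicatechin (7-OH free)
Conditions: MgBr2·OEt2 (3 equiv), toluene/Et2O, rt → 50 °C; 1 M HCl work-up
Reagents that add atoms: none
Why: Chelation-controlled ether cleavage: magnesium bridged between the formyl oxygen and O7 activates only the ortho benzyl group for SN2 attack by bromide, so O5 (para) and the remote benzyl ethers stay; O1 can also chelate but its carbon is a hindered secondary centre, and MgBr2 is preferred to stronger boron halides to keep the O1–C2 bond and the C2 configuration intact.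

Step 6
Reactants: 7 8-formyl-3,5,3',4'-tetra-O-benzyl-(+)-epicatechin (7-OH free); 8 4-bromo-1,2-bis(benzyloxy)benzene
Product: 10 [3,4-bis(benzyloxy)phenyl](7-HO-TBE-8-yl)methanol as both carbinol epimers, via aryl Grignard reagent 9 (not isolated)
Conditions: 8, Mg, THF, rt → 40 °C; then 7 (0.4 equiv relative to 9), THF, 0 °C → rt; pH 7 buffer
Reagents that add atoms: none
Why: Grignard formation and 1,2-addition to a salicylaldehyde; the first equivalent deprotonates O7 and the magnesium phenoxide chelate activates the formyl group for the second; the carbinol centre is formed without control, which does not matter because it becomes trigonal in step 9, and the neutral quench avoids premature quinone methide chemistry.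

Step 7
Reactants: 11 glycolic acid
Product: 13 (tert-butyldimethylsilyloxy)acetic acid, via bis-silylated glycolate 12 (not isolated)
Conditions: TBSCl (2.2 equiv), imidazole, DMF, rt; then K2CO3, MeOH/THF/H2O, rt; aq. KHSO4 to pH 4
Reagents that add atoms: tert-butyldimethylsilyl chloride, CC(C)(C)[Si](C)(C)Cl
Why: Silylation of hydroxyl and carboxyl groups, then selective hydrolysis of the far more labile silyl ester by carbonate; no stereocentre.

Step 8
Reactants: 13 (tert-butyldimethylsilyloxy)acetic acid
Product: 14 1-[(tert-butyldimethylsilyloxy)acetyl]imidazole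
Conditions: 1,1'-carbonyldiimidazole, CH2Cl2, rt; used without chromatography
Reagents that add atoms: 1,1'-carbonyldiimidazole, O=C(n1ccnc1)n1ccnc1
Why: Carboxyl activation with loss of CO2 and imidazole gives the acyl imidazole, the established precursor of azolium enolates in carbene catalysis; it is moisture-sensitive and is used fresh.

Step 9
Reactants: 10 [3,4-bis(benzyloxy)phenyl](7-HO-TBE-8-yl)methanol; 14 1-[(tert-butyldimethylsilyloxy)acetyl]imidazole
Product: 16 (3R,4R)-cis-3-(tert-butyldimethylsilyloxy)-4-[3,4-bis(benzyloxy)phenyl]-3,4-dihydrocoumarin ring fused to ring A of 3,5,3',4'-tetra-O-benzyl-(+)-epicatechin (lactone oxygen on C7; lactone C4 on C8), via o-quinone methide 15 (not isolated)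
Conditions: i-Pr2NEt (2 equiv), 4 Å MS, toluene, 40 °C; then 14 (2 equiv), (5aS,10bR)-2-mesityl-5a,10b-dihydro-4H,6H-indeno[2,1-b][1,2,4]triazolo[4,3-d][1,4]oxazin-2-ium tetrafluoroborate (15 mol %), toluene/THF, 0 °C
Reagents that add atoms: none
Why: Under amine base and sieves the C7 phenoxide of 10 expels hydroxide to give o-quinone methide 15, which is stabilised as a vinylogous ester by O5 and O1 and by the dialkoxyaryl group and is drawn (E), the aryl group turned away from the C7 carbonyl. The carbene released from the triazolium salt is acylated by 14 and the acyl azolium is deprotonated to the (Z)-azolium enolate; its α-carbon adds to the methide carbon with rearomatisation of ring A, and the C7 phenoxide then attacks the acyl azolium, closing the six-membered lactone by a 6-exo-trig acyl substitution and releasing the carbene. The closest known reaction is the carbene-catalysed formal (4+2) annulation of o-quinone methides with azolium enolates generated from acyl imidazoles, which gives 3,4-dihydrocoumarins. Both new centres, lactone C3 (R) and C4 (R), are set by the chiral carbene-bound enolate: the indane wall leaves one enolate face open so that the Re face of the α-carbon meets the Re face of the methide carbon, and the endo arrangement with the enolate oxygen under the oxadiene places silyloxy and aryl cis. The flavan centres lie five or more bonds from the reacting carbon and should exert little bias, so the selectivity needed is catalyst control; the substrate helps in that O7 is the only free oxygen ortho to the carbinol (one methide, one lactone) and O3 and O5 are benzylated. The kinetic cis lactone is preserved by the weak amine base, the low temperature and prompt reduction in step 10.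

Step 10
Reactants: 16 flavan-fused (3R,4R)-cis-lactone
Product: 17 (2R,3R)-3-[3,4-bis(benzyloxy)phenyl]-2-(tert-butyldimethylsilyloxy)-3-(7-HO-TBE-8-yl)propan-1-ol
Conditions: LiBH4, THF, 0 °C; aq. NH4Cl
Reagents that add atoms: none
Why: Hydride reduction of an aryl ester to a primary alcohol and a phenol; the activated lactone is reduced faster than it enolises, so C2 (R) is retained, and benzyl and silyl ethers are inert.

Step 11
Reactants: 17 (2R,3R)-3-[3,4-bis(benzyloxy)phenyl]-2-(tert-butyldimethylsilyloxy)-3-(7-HO-TBE-8-yl)propan-1-ol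
Product: 18 (2R,3R)-3-[3,4-bis(benzyloxy)phenyl]-2-(tert-butyldimethylsilyloxy)-3-(PBE-8-yl)propan-1-ol
Conditions: BnBr, K2CO3, Bu4NI (cat.), DMF, rt
Reagents that add atoms: benzyl bromide, BrCc1ccccc1
Why: Williamson etherification selective for the phenol, since carbonate does not deprotonate the primary alcohol; O7 is masked before the sulfonylation and the later O-arylation.

Step 12
Reactants: 18 (2R,3R)-3-[3,4-bis(benzyloxy)phenyl]-2-(tert-butyldimethylsilyloxy)-3-(PBE-8-yl)propan-1-ol
Product: 19 (2R,3R)-3-[3,4-bis(benzyloxy)phenyl]-2-(tert-butyldimethylsilyloxy)-3-(PBE-8-yl)propyl 4-methylbenzenesulfonate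
Conditions: TsCl, Et3N, DMAP (cat.), CH2Cl2, 0 °C → rt
Reagents that add atoms: p-toluenesulfonyl chloride, Cc1ccc(cc1)S(Cl)(=O)=O
Why: Sulfonylation of the only free hydroxyl turns the former lactone carbonyl carbon into an electrophilic CH2; no stereocentre is involved.

Step 13
Reactants: 19 (2R,3R)-3-[3,4-bis(benzyloxy)phenyl]-2-(tert-butyldimethylsilyloxy)-3-(PBE-8-yl)propyl 4-methylbenzenesulfonate
Product: 21 (R)-2-{(R)-[3,4-bis(benzyloxy)phenyl](PBE-8-yl)methyl}oxirane, via hydroxy tosylate alkoxide 20 (not isolated)
Conditions: Bu4NF, THF, 0 °C → rt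
Reagents that add atoms: none
Why: Fluoride cleaves the silyl ether and the alkoxide displaces the neighbouring primary tosylate (intramolecular Williamson reaction, 3-exo-tet); the C–O bond at the stereocentre is never broken, so its configuration is retained.

Step 14
Reactants: 22 1-bromo-3,5-bis(benzyloxy)benzene
Product: 23 1-bromo-2-iodo-3,5-bis(benzyloxy)benzene
Conditions: NIS, MeCN, rt, dark
Reagents that add atoms: N-iodosuccinimide, O=C1CCC(=O)N1I
Why: Electrophilic aromatic iodination; the position para to one benzyloxy group and ortho to the other is attacked rather than the position flanked by both, as is usual for 1-halo-3,5-dialkoxybenzenes.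

Step 15
Reactants: 21 (R)-2-{(R)-[3,4-bis(benzyloxy)phenyl](PBE-8-yl)methyl}oxirane; 23 1-bromo-2-iodo-3,5-bis(benzyloxy)benzene
Product: 25 (1R,2S)-1-[3,4-bis(benzyloxy)phenyl]-3-[2-bromo-4,6-bis(benzyloxy)phenyl]-1-(PBE-8-yl)propan-2-ol, via bromoaryl Grignard reagent 24 (not isolated)
Conditions: 23, i-PrMgCl·LiCl, THF, −40 °C; then CuI (10 mol %), 21, −40 → 0 °C; aq. NH4Cl
Reagents that add atoms: none
Why: Iodine–magnesium exchange takes the iodide selectively and gives an ortho-bromoaryl Grignard reagent that is stable below 0 °C; copper-catalysed SN2 opening of the terminal epoxide at CH2 forms the C3–C3a bond without touching either stereocentre and frees the C2 hydroxyl (the descriptor changes to S only because the substituent ranking changes).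

Step 16
Reactants: 25 (1R,2S)-1-[3,4-bis(benzyloxy)phenyl]-3-[2-bromo-4,6-bis(benzyloxy)phenyl]-1-(PBE-8-yl)propan-2-ol
Product: 26 (S)-4,6-bis(benzyloxy)-2-{(R)-[3,4-bis(benzyloxy)phenyl](PBE-8-yl)methyl}-2,3-dihydrobenzofuran
Conditions: CuI (10 mol %), 3,4,7,8-tetramethyl-1,10-phenanthroline (20 mol %), Cs2CO3, toluene, 110 °C
Reagents that add atoms: none
Why: Copper-catalysed intramolecular Ullmann-type O-arylation (5-exo) of the secondary alkoxide by the aryl bromide; the carbinol C–O bond is kept, so C2 retains its configuration, and the bromide is meta to both benzyloxy groups and so is not deactivated.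

Step 17
Reactants: 26 nona-O-benzyl ether of the target
Product: 27 CNP0280971.1
Conditions: H2 (1 atm), Pd(OH)2/C, THF/MeOH, rt; filtration under argon
Reagents that add atoms: none
Why: Hydrogenolysis of nine benzyl ethers under neutral conditions; the ring C–O bonds and the diarylmethine are not cleaved under these mild conditions, as in the deprotection of benzylated oligomeric flavan-3-ols, and no stereocentre is touched.

## Compound list

1 | (+)-epicatechin, (2S,3S)-2-(3,4-dihydroxyphenyl)chroman-3,5,7-triol | Oc1cc(O)c2c(c1)O[C@@H](c1ccc(O)c(O)c1)[C@@H](O)C2 | starting material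
2 | 5,7,3',4'-tetra-O-benzyl-(+)-epicatechin | c1c(OCc9ccccc9)cc(OCc9ccccc9)c3c1O[C@@H](c4ccc(OCc9ccccc9)c(OCc9ccccc9)c4)[C@@H](O)C3 | intermediate
3 | 8-bromo-5,7,3',4'-tetra-O-benzyl-(+)-epicatechin | Brc1c(OCc9ccccc9)cc(OCc9ccccc9)c3c1O[C@@H](c4ccc(OCc9ccccc9)c(OCc9ccccc9)c4)[C@@H](O)C3 | intermediate
4 | 8-bromo-3,5,7,3',4'-penta-O-benzyl-(+)-epicatechin | Brc1c(OCc9ccccc9)cc(OCc9ccccc9)c3c1O[C@@H](c4ccc(OCc9ccccc9)c(OCc9ccccc9)c4)[C@@H](OCc9ccccc9)C3 | intermediate
5 | 8-lithio-3,5,7,3',4'-penta-O-benzyl-(+)-epicatechin | [Li]c1c(OCc9ccccc9)cc(OCc9ccccc9)c3c1O[C@@H](c4ccc(OCc9ccccc9)c(OCc9ccccc9)c4)[C@@H](OCc9ccccc9)C3 | intermediate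
6 | 8-formyl-3,5,7,3',4'-penta-O-benzyl-(+)-epicatechin | O=Cc1c(OCc9ccccc9)cc(OCc9ccccc9)c3c1O[C@@H](c4ccc(OCc9ccccc9)c(OCc9ccccc9)c4)[C@@H](OCc9ccccc9)C3 | intermediate
7 | 8-formyl-3,5,3',4'-tetra-O-benzyl-(+)-epicatechin, 7-OH free | O=Cc1c(O)cc(OCc9ccccc9)c3c1O[C@@H](c4ccc(OCc9ccccc9)c(OCc9ccccc9)c4)[C@@H](OCc9ccccc9)C3 | intermediate
8 | 4-bromo-1,2-bis(benzyloxy)benzene | Brc1ccc(OCc2ccccc2)c(OCc2ccccc2)c1 | starting material
9 | 3,4-bis(benzyloxy)phenylmagnesium bromide | Br[Mg]c1ccc(OCc2ccccc2)c(OCc2ccccc2)c1 | intermediate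
10 | [3,4-bis(benzyloxy)phenyl](7-HO-TBE-8-yl)methanol, both carbinol epimers | OC(c4ccc(OCc9ccccc9)c(OCc9ccccc9)c4)c1c(O)cc(OCc9ccccc9)c3c1O[C@@H](c4ccc(OCc9ccccc9)c(OCc9ccccc9)c4)[C@@H](OCc9ccccc9)C3 | intermediate
11 | glycolic acid | OCC(=O)O | starting material
12 | tert-butyldimethylsilyl (tert-butyldimethylsilyloxy)acetate | CC(C)(C)[Si](C)(C)OCC(=O)O[Si](C)(C)C(C)(C)C | intermediate
13 | (tert-butyldimethylsilyloxy)acetic acid | CC(C)(C)[Si](C)(C)OCC(=O)O | intermediate
14 | 1-[(tert-butyldimethylsilyloxy)acetyl]imidazole | O=C(CO[Si](C)(C)C(C)(C)C)n1ccnc1 | intermediate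
15 | o-quinone methide, (2S,3S,E)-3,5-bis(benzyloxy)-2-[3,4-bis(benzyloxy)phenyl]-8-[3,4-bis(benzyloxy)benzylidene]-3,4-dihydro-2H-chromen-7(8H)-one | O=C1C=C(OCc9ccccc9)C2=C(O[C@@H](c4ccc(OCc9ccccc9)c(OCc9ccccc9)c4)[C@@H](OCc9ccccc9)C2)/C1=C\c1ccc(OCc9ccccc9)c(OCc9ccccc9)c1 | intermediate
16 | flavan-fused (3R,4R)-cis-3-(tert-butyldimethylsilyloxy)-4-[3,4-bis(benzyloxy)phenyl]-3,4-dihydrocoumarin (lactone O on flavan C7, lactone C4 on flavan C8; flavan 2S,3S, tetra-O-benzyl) | O=C1[C@H](O[Si](C)(C)C(C)(C)C)[C@H](c4ccc(OCc9ccccc9)c(OCc9ccccc9)c4)c2c(O1)cc(OCc9ccccc9)c3c2O[C@@H](c4ccc(OCc9ccccc9)c(OCc9ccccc9)c4)[C@@H](OCc9ccccc9)C3 | intermediate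
17 | (2R,3R)-3-[3,4-bis(benzyloxy)phenyl]-2-(tert-butyldimethylsilyloxy)-3-(7-HO-TBE-8-yl)propan-1-ol | OC[C@H](O[Si](C)(C)C(C)(C)C)[C@H](c4ccc(OCc9ccccc9)c(OCc9ccccc9)c4)c2c(O)cc(OCc9ccccc9)c3c2O[C@@H](c4ccc(OCc9ccccc9)c(OCc9ccccc9)c4)[C@@H](OCc9ccccc9)C3 | intermediate
18 | (2R,3R)-3-[3,4-bis(benzyloxy)phenyl]-2-(tert-butyldimethylsilyloxy)-3-(PBE-8-yl)propan-1-ol | OC[C@H](O[Si](C)(C)C(C)(C)C)[C@H](c4ccc(OCc9ccccc9)c(OCc9ccccc9)c4)c2c(OCc9ccccc9)cc(OCc9ccccc9)c3c2O[C@@H](c4ccc(OCc9ccccc9)c(OCc9ccccc9)c4)[C@@H](OCc9ccccc9)C3 | intermediate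
19 | (2R,3R)-3-[3,4-bis(benzyloxy)phenyl]-2-(tert-butyldimethylsilyloxy)-3-(PBE-8-yl)propyl 4-methylbenzenesulfonate | Cc1ccc(cc1)S(=O)(=O)OC[C@H](O[Si](C)(C)C(C)(C)C)[C@H](c4ccc(OCc9ccccc9)c(OCc9ccccc9)c4)c2c(OCc9ccccc9)cc(OCc9ccccc9)c3c2O[C@@H](c4ccc(OCc9ccccc9)c(OCc9ccccc9)c4)[C@@H](OCc9ccccc9)C3 | intermediate
20 | (2R,3R)-3-[3,4-bis(benzyloxy)phenyl]-2-hydroxy-3-(PBE-8-yl)propyl 4-methylbenzenesulfonate, formed as its alkoxide | Cc1ccc(cc1)S(=O)(=O)OC[C@H](O)[C@H](c4ccc(OCc9ccccc9)c(OCc9ccccc9)c4)c2c(OCc9ccccc9)cc(OCc9ccccc9)c3c2O[C@@H](c4ccc(OCc9ccccc9)c(OCc9ccccc9)c4)[C@@H](OCc9ccccc9)C3 | intermediate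
21 | (R)-2-{(R)-[3,4-bis(benzyloxy)phenyl](PBE-8-yl)methyl}oxirane | C1O[C@@H]1[C@H](c4ccc(OCc9ccccc9)c(OCc9ccccc9)c4)c2c(OCc9ccccc9)cc(OCc9ccccc9)c3c2O[C@@H](c4ccc(OCc9ccccc9)c(OCc9ccccc9)c4)[C@@H](OCc9ccccc9)C3 | intermediate
22 | 1-bromo-3,5-bis(benzyloxy)benzene | Brc1cc(OCc2ccccc2)cc(OCc2ccccc2)c1 | starting material
23 | 1-bromo-2-iodo-3,5-bis(benzyloxy)benzene | Brc1cc(OCc2ccccc2)cc(OCc2ccccc2)c1I | intermediate
24 | 2-bromo-4,6-bis(benzyloxy)phenylmagnesium chloride (LiCl complex) | Brc1cc(OCc2ccccc2)cc(OCc2ccccc2)c1[Mg]Cl | intermediate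
25 | (1R,2S)-1-[3,4-bis(benzyloxy)phenyl]-3-[2-bromo-4,6-bis(benzyloxy)phenyl]-1-(PBE-8-yl)propan-2-ol | Brc1cc(OCc9ccccc9)cc(OCc9ccccc9)c1C[C@H](O)[C@H](c4ccc(OCc9ccccc9)c(OCc9ccccc9)c4)c2c(OCc9ccccc9)cc(OCc9ccccc9)c3c2O[C@@H](c4ccc(OCc9ccccc9)c(OCc9ccccc9)c4)[C@@H](OCc9ccccc9)C3 | intermediate
26 | (S)-4,6-bis(benzyloxy)-2-{(R)-[3,4-bis(benzyloxy)phenyl](PBE-8-yl)methyl}-2,3-dihydrobenzofuran, the nona-O-benzyl ether of the target | c9ccccc9COc1cc(OCc9ccccc9)c2c(c1)O[C@H]([C@H](c1ccc(OCc9ccccc9)c(OCc9ccccc9)c1)c1c(OCc9ccccc9)cc(OCc9ccccc9)c3c1O[C@@H](c1ccc(OCc9ccccc9)c(OCc9ccccc9)c1)[C@@H](OCc9ccccc9)C3)C2 | intermediate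
27 | CNP0280971.1, (2S,3S)-flavan-3-ol bearing at C8 the (R)-methine that carries a 3,4-dihydroxyphenyl group and the (S)-4,6-dihydroxy-2,3-dihydrobenzofuran-2-yl group | Oc1cc(O)c2c(c1)O[C@H]([C@H](c1ccc(O)c(O)c1)c1c(O)cc(O)c3c1O[C@@H](c1ccc(O)c(O)c1)[C@@H](O)C3)C2 | target

## Step count and least certain steps

Total: 17 steps. Longest linear sequence: 14 steps from 1 (steps 1–6, 9–13, 15–17).

Step 9 (key step). The most likely failure is insufficient facial selectivity. Catalyst control has to override an enantiopure substrate whose methide geometry is not fixed by an ortho hydrogen, since both flanks of C8 carry oxygen. The cis relationship can also erode by enolisation of the lactone, and O-acylation of 10 before it ionises would consume the acyl donor. The fallback replaces catalyst control by auxiliary control and sets out from 10 and 13. Acid 13 is joined through its pivaloyl mixed anhydride to lithiated (S)-4-benzyloxazolidin-2-one to give (S)-4-benzyl-3-[(tert-butyldimethylsilyloxy)acetyl]oxazolidin-2-one F1. Carbinol 10 is dehydrated to 15 over 4 Å sieves in warm toluene. The sodium (Z)-enolate of F1 (NaN(SiMe3)2, THF, −78 °C) is added to 15 in a Michael addition, giving the phenoxide of the open-chain imide adduct F2. On warming, this phenoxide expels the oxazolidinone and closes lactone 16, where the route is rejoined. The auxiliary sends the electrophile to the enolate face opposite its benzyl group, which corresponds to the (R) α-centre. The methine centre then rests on simple diastereoselection; because the flavan is enantiopure, all stereoisomers are diastereomers and can be separated.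

Step 5. The most likely failure is competing coordination of the Lewis acid to O1, with ionisation of the benzylic O1–C2 bond and erosion of the 2,3-cis configuration. Partial loss of the O5 benzyl group or degradation of the electron-rich aldehyde are also possible. The fallback moves the ether cleavage to a diaryl ketone and sets out from 6. Grignard reagent 9 is added to 6 to give the 7-O-benzyl carbinol [3,4-bis(benzyloxy)phenyl](PBE-8-yl)methanol F3. Dess–Martin periodinane oxidises it to the ketone [3,4-bis(benzyloxy)phenyl](PBE-8-yl)methanone F4. One equivalent of BCl3 in CH2Cl2 at −78 °C, chelated between the more basic, non-enolisable ketone oxygen and O7, removes the ortho benzyl group to give the hydroxy ketone [3,4-bis(benzyloxy)phenyl](7-HO-TBE-8-yl)methanone F5. NaBH4 in THF/EtOH at 0 °C, stopped at the alcohol stage, returns the route at 10 and bypasses 7 and step 6. This costs two more steps.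

Step 10. The most likely failure is 1,2 oxygen-to-oxygen silyl migration in the alkoxyborate formed on reduction (or under carbonate in step 11). It would scramble which of the two vicinal hydroxyls is free and so misdirect the sulfonylation. The fallback does without the silyl group as the differentiating element and sets out from 18, whichever oxygen carries the silyl group. Bu4NF gives the diol (2R,3R)-3-[3,4-bis(benzyloxy)phenyl]-3-(PBE-8-yl)propane-1,2-diol F6. Tin-catalysed sulfonylation (Bu2SnO cat., TsCl, Et3N, CH2Cl2) selects the primary hydroxyl and gives 20, and K2CO3 in MeOH closes the epoxide, rejoining the route at 21.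

Step 15. The most likely failure is slow opening of the epoxide by a doubly ortho-substituted arylcopper species. Chloride opening to a chlorohydrin, aryne formation on warming and alkylation of the reagent by the 2-iodopropane formed in the exchange can then take over. The fallback reverses the polarity and sets out from 19. NaI in acetone gives the primary iodide F7 (the iodide corresponding to 19, configuration unchanged). Zinc dust with LiCl in THF gives the alkylzinc iodide F8. A Negishi coupling with 23 (Pd(OAc)2, 2-dicyclohexylphosphino-2',6'-dimethoxybiphenyl, THF, rt) takes place at the carbon–iodine bond in preference to the carbon–bromine bond and gives the tert-butyldimethylsilyl ether of 25, F9. Bu4NF then rejoins the route at 25. β-Elimination of the silyloxy group from F8 is the hazard of this detour.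

Step 16. The most likely failure is slow carbon–oxygen bond formation at the hindered secondary alkoxide, with hydrodebromination competing. The fallback turns the aryl partner into a nucleophile and sets out from 25. Miyaura borylation (B2pin2, PdCl2(dppf), KOAc, dioxane, 80 °C) gives the aryl pinacolboronate F10. An oxidative Chan–Lam etherification (Cu(OAc)2, pyridine, 4 Å MS, air, CH2Cl2) closes the ring with retention at C2 and rejoins the route at 26.

## Further compounds

F1 | step 9 | (S)-4-benzyl-3-[(tert-butyldimethylsilyloxy)acetyl]oxazolidin-2-one | O=C1OC[C@H](Cc2ccccc2)N1C(=O)CO[Si](C)(C)C(C)(C)C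
F2 | step 9 | (S)-4-benzyl-3-[(2R,3R)-3-[3,4-bis(benzyloxy)phenyl]-2-(tert-butyldimethylsilyloxy)-3-(7-HO-TBE-8-yl)propanoyl]oxazolidin-2-one | O=C1OC[C@H](Cc2ccccc2)N1C(=O)[C@H](O[Si](C)(C)C(C)(C)C)[C@H](c4ccc(OCc9ccccc9)c(OCc9ccccc9)c4)c5c(O)cc(OCc9ccccc9)c3c5O[C@@H](c4ccc(OCc9ccccc9)c(OCc9ccccc9)c4)[C@@H](OCc9ccccc9)C3
F3 | step 5 | [3,4-bis(benzyloxy)phenyl](PBE-8-yl)methanol, both carbinol epimers | OC(c4ccc(OCc9ccccc9)c(OCc9ccccc9)c4)c1c(OCc9ccccc9)cc(OCc9ccccc9)c3c1O[C@@H](c4ccc(OCc9ccccc9)c(OCc9ccccc9)c4)[C@@H](OCc9ccccc9)C3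
F4 | step 5 | [3,4-bis(benzyloxy)phenyl](PBE-8-yl)methanone | O=C(c4ccc(OCc9ccccc9)c(OCc9ccccc9)c4)c1c(OCc9ccccc9)cc(OCc9ccccc9)c3c1O[C@@H](c4ccc(OCc9ccccc9)c(OCc9ccccc9)c4)[C@@H](OCc9ccccc9)C3
F5 | step 5 | [3,4-bis(benzyloxy)phenyl](7-HO-TBE-8-yl)methanone | O=C(c4ccc(OCc9ccccc9)c(OCc9ccccc9)c4)c1c(O)cc(OCc9ccccc9)c3c1O[C@@H](c4ccc(OCc9ccccc9)c(OCc9ccccc9)c4)[C@@H](OCc9ccccc9)C3
F6 | step 10 | (2R,3R)-3-[3,4-bis(benzyloxy)phenyl]-3-(PBE-8-yl)propane-1,2-diol | OC[C@H](O)[C@H](c4ccc(OCc9ccccc9)c(OCc9ccccc9)c4)c2c(OCc9ccccc9)cc(OCc9ccccc9)c3c2O[C@@H](c4ccc(OCc9ccccc9)c(OCc9ccccc9)c4)[C@@H](OCc9ccccc9)C3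
F7 | step 15 | tert-butyl{[(2R,3R)-3-[3,4-bis(benzyloxy)phenyl]-1-iodo-3-(PBE-8-yl)propan-2-yl]oxy}dimethylsilane | IC[C@H](O[Si](C)(C)C(C)(C)C)[C@H](c4ccc(OCc9ccccc9)c(OCc9ccccc9)c4)c2c(OCc9ccccc9)cc(OCc9ccccc9)c3c2O[C@@H](c4ccc(OCc9ccccc9)c(OCc9ccccc9)c4)[C@@H](OCc9ccccc9)C3
F8 | step 15 | [(2R,3R)-3-[3,4-bis(benzyloxy)phenyl]-2-(tert-butyldimethylsilyloxy)-3-(PBE-8-yl)propyl]zinc iodide | I[Zn]C[C@H](O[Si](C)(C)C(C)(C)C)[C@H](c4ccc(OCc9ccccc9)c(OCc9ccccc9)c4)c2c(OCc9ccccc9)cc(OCc9ccccc9)c3c2O[C@@H](c4ccc(OCc9ccccc9)c(OCc9ccccc9)c4)[C@@H](OCc9ccccc9)C3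
F9 | step 15 | tert-butyldimethylsilyl ether of 25, (1R,2S) | Brc1cc(OCc9ccccc9)cc(OCc9ccccc9)c1C[C@H](O[Si](C)(C)C(C)(C)C)[C@H](c4ccc(OCc9ccccc9)c(OCc9ccccc9)c4)c2c(OCc9ccccc9)cc(OCc9ccccc9)c3c2O[C@@H](c4ccc(OCc9ccccc9)c(OCc9ccccc9)c4)[C@@H](OCc9ccccc9)C3
F10 | step 16 | (1R,2S)-1-[3,4-bis(benzyloxy)phenyl]-3-[2,4-bis(benzyloxy)-6-(4,4,5,5-tetramethyl-1,3,2-dioxaborolan-2-yl)phenyl]-1-(PBE-8-yl)propan-2-ol | CC1(C)OB(OC1(C)C)c1cc(OCc9ccccc9)cc(OCc9ccccc9)c1C[C@H](O)[C@H](c4ccc(OCc9ccccc9)c(OCc9ccccc9)c4)c2c(OCc9ccccc9)cc(OCc9ccccc9)c3c2O[C@@H](c4ccc(OCc9ccccc9)c(OCc9ccccc9)c4)[C@@H](OCc9ccccc9)C3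
A1 | alternative 1 | methyl 2-diazo-2-{2-[(R)-2-[3,4-bis(benzyloxy)phenyl]-2-(PBE-8-yl)ethoxy]-4,6-bis(triisopropylsilyloxy)phenyl}acetate | COC(=O)C(=[N+]=[N-])c2c(O[Si](C(C)C)(C(C)C)C(C)C)cc(O[Si](C(C)C)(C(C)C)C(C)C)cc2OC[C@H](c1ccc(OCc9ccccc9)c(OCc9ccccc9)c1)c1c(OCc9ccccc9)cc(OCc9ccccc9)c3c1O[C@@H](c1ccc(OCc9ccccc9)c(OCc9ccccc9)c1)[C@@H](OCc9ccccc9)C3
A2 | alternative 1 | methyl cis-2-{[3,4-bis(benzyloxy)phenyl](PBE-8-yl)methyl}-4,6-bis(triisopropylsilyloxy)-2,3-dihydrobenzofuran-3-carboxylate | COC(=O)[C@@H]1c2c(O[Si](C(C)C)(C(C)C)C(C)C)cc(O[Si](C(C)C)(C(C)C)C(C)C)cc2O[C@@H]1[C@H](c1ccc(OCc9ccccc9)c(OCc9ccccc9)c1)c1c(OCc9ccccc9)cc(OCc9ccccc9)c3c1O[C@@H](c1ccc(OCc9ccccc9)c(OCc9ccccc9)c1)[C@@H](OCc9ccccc9)C3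
A3 | alternative 2 | 3-(benzyloxy)-4-[(2S,3R)-2-(benzyloxy)-3-[3,4-bis(benzyloxy)phenyl]-3-(tert-butyldimethylsilyloxy)propyl]cyclobut-2-en-1-one, either configuration at C4 | O=C1C=C(OCc9ccccc9)C1C[C@H](OCc9ccccc9)[C@H](O[Si](C)(C)C(C)(C)C)c2ccc(OCc9ccccc9)c(OCc9ccccc9)c2
A4 | alternative 2 | (S)-4,6-bis(benzyloxy)-2-[(R)-1-[3,4-bis(benzyloxy)phenyl]-3-(triisopropylsilyloxy)prop-2-yn-1-yl]-2,3-dihydrobenzofuran | CC(C)[Si](C(C)C)(C(C)C)OC#C[C@@H](c4ccc(OCc9ccccc9)c(OCc9ccccc9)c4)[C@@H]5Cc6c(OCc9ccccc9)cc(OCc9ccccc9)cc6O5
A5 | alternative 2 | ring A phenol with the methine at C8, triisopropylsilyloxy at C7, benzyloxy at C5 and the C2–C4 chain at C4a | Oc1c([C@@H](c4ccc(OCc9ccccc9)c(OCc9ccccc9)c4)[C@@H]5Cc6c(OCc9ccccc9)cc(OCc9ccccc9)cc6O5)c(O[Si](C(C)C)(C(C)C)C(C)C)cc(OCc9ccccc9)c1C[C@H](OCc9ccccc9)[C@H](O[Si](C)(C)C(C)(C)C)c2ccc(OCc9ccccc9)c(OCc9ccccc9)c2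
A6 | alternative 3 | 3,5-bis(benzyloxy)-2-(hydroxymethyl)-6-{(R)-[3,4-bis(benzyloxy)phenyl][(S)-4,6-bis(benzyloxy)-2,3-dihydrobenzofuran-2-yl]methyl}phenol | OCc3c(OCc9ccccc9)cc(OCc9ccccc9)c([C@@H](c1ccc(OCc9ccccc9)c(OCc9ccccc9)c1)[C@@H]1Cc2c(OCc9ccccc9)cc(OCc9ccccc9)cc2O1)c3O
A7 | alternative 3 | (Z)-2-[3,4-bis(benzyloxy)phenyl]vinyl acetate | CC(=O)O/C=C\c1ccc(OCc2ccccc2)c(OCc2ccccc2)c1
A8 | alternative 3 | octa-O-benzyl 3-O-acetyl derivative of the target | c9ccccc9COc1cc(OCc9ccccc9)c2c(c1)O[C@H]([C@H](c1ccc(OCc9ccccc9)c(OCc9ccccc9)c1)c1c(OCc9ccccc9)cc(OCc9ccccc9)c3c1O[C@@H](c1ccc(OCc9ccccc9)c(OCc9ccccc9)c1)[C@@H](OC(C)=O)C3)C2
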